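**Retrosynthetic overview**

1. The target is ring A (gem-dimethyl dienone) –CH2– ring B (central butyrylphloroglucinol) –CH2– ring C (methoxy arene). The last bond cut is ring A–CH2–ring B: the one free ring B carbon of the B–C unit 15 adds to the ring A methide released from Mannich base 20.
2. 15 goes back to pentaphenol 13 by a double Friedel–Crafts butyrylation (ring C C5 and one of the two equivalent ring B carbons), and 13 to tribenzyl ether 12 by hydrogenolysis.
3. Feature: ring C (C1 bridge CH2, C2 OH, C3 CH3, C4 OCH3, C5 butyryl, C6 OH) without its C5 butyryl group is an isomer of a 4-methoxy-5-methyl-6-alkyl-2-pyranone. In that ring the 4-OH is the only hydroxyl there is to methylate, so the single O-methyl group of the target is placed without choosing among phenols.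
4. Key cut: the C1–C6 bond of ring C in 12 leads back to pyranone 10 (lactone opened, ketone CH2 acylated by the ester). 10 comes from 4-methoxy-5,6-dimethyl-2-pyranone 5 and aldehyde 7 (vinylogous aldol condensation, then alkene hydrogenation), and 5 from 3-methylpentane-2,4-dione and dimethyl carbonate.
5. Ring order: pyranone (step 2); ring C by isomerisation of the pyranone (step 7, ring B enters as a bought arene); ring A by dearomatising gem-dimethylation of phlorobutyrophenone (step 11); union in step 13.

Key step: step 7

Remark: 8 and 11 each carry one stereocentre and are racemic; the target has none, so no step has to control configuration. Ring A is written in the enol form of the target structure, and 2,4,6-trihydroxybenzaldehyde is taken as the commercial source of ring B.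

**Route**

Step 1
Reactants: 1 3-methylpentane-2,4-dione; 2 dimethyl carbonate
Product: 3 methyl 4-methyl-3,5-dioxohexanoate
Conditions: LiN(i-Pr)2 (3.1 equiv), THF, −78 → 0 °C; then 2, −78 °C → rt; aq. HCl
Reagents that add atoms: dimethyl carbonate (2), COC(=O)OC
Why: The diketone is deprotonated twice and the dianion reacts at its more basic terminal CH2 carbon with the carbonate (Claisen-type C-acylation of a 1,3-diketone dianion), the third equivalent of base covering the more acidic keto ester that forms.

Step 2
Reactants: 3 methyl 4-methyl-3,5-dioxohexanoate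
Product: 4 4-hydroxy-5,6-dimethyl-2H-pyran-2-one
Conditions: DBU (1.2 equiv), PhMe, reflux; aq. HCl
Reagents that add atoms: none
Why: DBU enolises the C5 ketone and its oxygen closes on the ester carbonyl with loss of methanol (6-exo-trig lactonisation of a 3,5-dioxo ester, the standard route to 4-hydroxy-2-pyranones).

Step 3
Reactants: 4 4-hydroxy-5,6-dimethyl-2H-pyran-2-one
Product: 5 4-methoxy-5,6-dimethyl-2H-pyran-2-one
Conditions: Me2SO4, K2CO3, acetone, reflux
Reagents that add atoms: dimethyl sulfate, COS(=O)(=O)OC
Why: Williamson-type O-methylation of the vinylogous acid with a hard electrophile should give mainly the 4-methoxy-2-pyranone (the isomeric 2-methoxy-4-pyranone is the usual minor product to be removed), and this single O-methylation fixes the future C4 OCH3 of ring C.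

Step 4
Reactants: 6 2,4,6-trihydroxybenzaldehyde
Product: 7 2,4,6-tris(benzyloxy)benzaldehyde
Conditions: BnBr (3.6 equiv), K2CO3, DMF, 60 °C
Reagents that add atoms: benzyl bromide, BrCc1ccccc1
Why: Williamson etherification of all three phenols, in which the formyl group lowers the C-nucleophilicity of the ring enough for O-benzylation to prevail and which gives ring B a protection that is stable to base and removable by hydrogenolysis.

Step 5
Reactants: 5 4-methoxy-5,6-dimethyl-2H-pyran-2-one; 7 2,4,6-tris(benzyloxy)benzaldehyde
Product: 9 4-methoxy-5-methyl-6-{(E)-2-[2,4,6-tris(benzyloxy)phenyl]ethenyl}-2H-pyran-2-one, via aldol adduct 8 (not isolated)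
Conditions: Mg(OMe)2, MeOH, reflux; aq. HCl
Reagents that add atoms: none
Why: Mg(OMe)2 deprotonates only the 6-methyl group of 5 (an anion at the 5-methyl group is not conjugated to the lactone carbonyl), and the vinylogous enolate adds to 7 and dehydrates by E1cB to the E-styrylpyranone (vinylogous aldol condensation, the classical entry to 6-styryl-4-methoxy-2-pyranones), which brings in ring B as an aldehyde and so avoids a 2,4,6-trialkoxybenzyl halide that would ionise on handling.

Step 6
Reactants: 9 4-methoxy-5-methyl-6-{(E)-2-[2,4,6-tris(benzyloxy)phenyl]ethenyl}-2H-pyran-2-one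
Product: 10 4-methoxy-5-methyl-6-{2-[2,4,6-tris(benzyloxy)phenyl]ethyl}-2H-pyran-2-one
Conditions: H2 (4 bar), RhCl(PPh3)3 (10 mol %), PhMe–EtOH, 50 °C
Reagents that add atoms: none
Why: Homogeneous hydrogenation with RhCl(PPh3)3 saturates the disubstituted styryl double bond but cannot hydrogenolyse aryl benzyl ethers and leaves the tri- and tetrasubstituted, ester-conjugated double bonds of the pyranone alone.

Step 7
Reactants: 10 4-methoxy-5-methyl-6-{2-[2,4,6-tris(benzyloxy)phenyl]ethyl}-2H-pyran-2-one
Product: 12 5-methoxy-4-methyl-2-{[2,4,6-tris(benzyloxy)phenyl]methyl}benzene-1,3-diol, via open-chain methoxy keto ester 11 (not isolated)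
Conditions: Mg(OMe)2 (2 equiv), MeOH, reflux; then NaOMe (6 equiv), MeOH–PhMe, 110 °C, sealed vessel, degassed; aq. HCl
Reagents that add atoms: none
Why: Methoxide, delivered on magnesium that also holds the opened chain as a chelate, adds to the lactone carbonyl of 10 and opens the ring to the methoxy keto ester 11, whose ester carbon and ketone chain start cis on the enoate double bond because both came from the ring; under NaOMe at 110 °C the ketone enolises towards the CH2 that carries the arylmethyl group, this carbon (C1 of ring C) attacks the ester carbon (C6), methoxide is expelled and the 5-methoxycyclohexene-1,3-dione tautomerises to the arene. The closest known reaction type is the base-induced Claisen-type isomerisation of 4-methoxy-6-alkyl-2-pyranones into phloroglucinol monomethyl ethers, which needs forcing conditions. Ring C closes in a 6-(enolendo)-exo-trig mode and no stereocentre is formed. The step needs C-acylation by the less acidic C1 enolate: deprotonation at the more acidic C3 gives a delocalised anion that cannot reach the ester through carbon and can only re-close to the pyranone through oxygen or rotate about the enoate bond, both reversibly, whereas closure from C1 is followed by aromatisation to a phenoxide and is irreversible, so the equilibrating species should drain into 12. The benzyl ethers of ring B are inert to methoxide, and C5 is left as the only unsubstituted carbon of ring C, so the later butyrylation must land between OCH3 and OH.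

Step 8
Reactants: 12 5-methoxy-4-methyl-2-{[2,4,6-tris(benzyloxy)phenyl]methyl}benzene-1,3-diol
Product: 13 2-[(2,6-dihydroxy-4-methoxy-3-methylphenyl)methyl]benzene-1,3,5-triol
Conditions: H2 (1 atm), 10% Pd/C, EtOAc–MeOH, rt
Reagents that add atoms: none
Why: Hydrogenolysis of the three aryl benzyl ethers over palladium on carbon under neutral conditions frees ring B for acylation, while the diarylmethane C–C bond and the methyl ether are not touched.

Step 9
Reactants: 13 2-[(2,6-dihydroxy-4-methoxy-3-methylphenyl)methyl]benzene-1,3,5-triol; 14 butyryl chloride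
Product: 15 1-{3-[(3-butanoyl-2,6-dihydroxy-4-methoxy-5-methylphenyl)methyl]-2,4,6-trihydroxyphenyl}butan-1-one
Conditions: 14 (2.2 equiv), AlCl3 (7 equiv), CH2Cl2–PhNO2, 0 °C → rt; ice, aq. HCl
Reagents that add atoms: butyryl chloride (14), CCCC(=O)Cl
Why: Friedel–Crafts acylation of the two electron-rich rings, in which ring C has only C5 free (ortho to OH and OCH3, para to OH), the two free carbons of ring B are equivalent, and each ring should stop after one acylation because the chelated ketone deactivates it, so that one pot gives a single bis-ketone whichever ring reacts first.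

Step 10
Reactants: 16 phloroglucinol; 14 butyryl chloride
Product: 17 1-(2,4,6-trihydroxyphenyl)butan-1-one
Conditions: 14 (1.0 equiv), AlCl3 (3 equiv), CH2Cl2–PhNO2, rt → 40 °C; aq. HCl
Reagents that add atoms: butyryl chloride (14), CCCC(=O)Cl
Why: Friedel–Crafts monoacylation of phloroglucinol, which stops after one acyl group because the hydrogen-bonded ketone deactivates the ring.

Step 11
Reactants: 17 1-(2,4,6-trihydroxyphenyl)butan-1-one
Product: 19 2-butanoyl-3,5-dihydroxy-6,6-dimethylcyclohexa-2,4-dien-1-one, via C-methyl ketone 18 (not isolated)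
Conditions: NaOMe (4 equiv), MeI (3 equiv), MeOH, 0 °C → rt; aq. HCl
Reagents that add atoms: iodomethane, CI
Why: Base-mediated double C-methylation of the acylphloroglucinol, in which the phenoxide reacts through carbon and the carbon already methylated in 18 reacts a second time to give the dearomatised gem-dimethyl trione enol (the classical route to acylfilicinic acids), with under- and over-methylated products to be separated.

Step 12
Reactants: 19 2-butanoyl-3,5-dihydroxy-6,6-dimethylcyclohexa-2,4-dien-1-one
Product: 20 2-butanoyl-4-[(dimethylamino)methyl]-3,5-dihydroxy-6,6-dimethylcyclohexa-2,4-dien-1-one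
Conditions: [CH2=NMe2]I (1.1 equiv), i-Pr2NEt (1.0 equiv), CH2Cl2, 0 °C → rt
Reagents that add atoms: dimethylmethylideneammonium iodide, C=[N+](C)C.[I-]
Why: Mannich reaction of the preformed iminium salt at C4, the only unsubstituted enol carbon of ring A, gives a precursor of the ring A methide that has no nucleophilic ring carbon left for self-coupling.

Step 13
Reactants: 15 1-{3-[(3-butanoyl-2,6-dihydroxy-4-methoxy-5-methylphenyl)methyl]-2,4,6-trihydroxyphenyl}butan-1-one; 20 2-butanoyl-4-[(dimethylamino)methyl]-3,5-dihydroxy-6,6-dimethylcyclohexa-2,4-dien-1-one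
Product: 22 Filixsaure (2-butanoyl-4-{[3-butanoyl-5-[(3-butanoyl-2,6-dihydroxy-4-methoxy-5-methylphenyl)methyl]-2,4,6-trihydroxyphenyl]methyl}-3,5-dihydroxy-6,6-dimethylcyclohexa-2,4-dien-1-one), via ring A methide 21 (not isolated)
Conditions: 20 (1.2 equiv), 1,4-dioxane, 80 °C, N2 sweep
Reagents that add atoms: none
Why: On heating the Mannich base loses dimethylamine by E1cB to the cross-conjugated methide 21, which is captured in a Michael addition by the single unsubstituted ring carbon of 15 (ring B, between two OH groups; ring C is fully substituted), the quinone-methide type alkylation used for methylene-bridged acylphloroglucinols, under neutral conditions that avoid base-induced scrambling of the CH2 bridges.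

**Compound list**

1 | 3-methylpentane-2,4-dione | CC(=O)C(C)C(C)=O | starting material
2 | dimethyl carbonate | COC(=O)OC | starting material
3 | methyl 4-methyl-3,5-dioxohexanoate (racemic) | COC(=O)CC(=O)C(C)C(C)=O | intermediate
4 | 4-hydroxy-5,6-dimethyl-2H-pyran-2-one | CC1=C(C)C(O)=CC(=O)O1 | intermediate
5 | 4-methoxy-5,6-dimethyl-2H-pyran-2-one | COC1=CC(=O)OC(C)=C1C | intermediate
6 | 2,4,6-trihydroxybenzaldehyde | O=Cc1c(O)cc(O)cc1O | starting material
7 | 2,4,6-tris(benzyloxy)benzaldehyde | O=Cc1c(OCc2ccccc2)cc(OCc2ccccc2)cc1OCc1ccccc1 | intermediate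
8 | 6-{2-hydroxy-2-[2,4,6-tris(benzyloxy)phenyl]ethyl}-4-methoxy-5-methyl-2H-pyran-2-one (racemic; not isolated) | COC1=CC(=O)OC(CC(O)c2c(OCc3ccccc3)cc(OCc3ccccc3)cc2OCc2ccccc2)=C1C | intermediate
9 | 4-methoxy-5-methyl-6-{(E)-2-[2,4,6-tris(benzyloxy)phenyl]ethenyl}-2H-pyran-2-one | COC1=CC(=O)OC(/C=C/c2c(OCc3ccccc3)cc(OCc3ccccc3)cc2OCc2ccccc2)=C1C | intermediate
10 | 4-methoxy-5-methyl-6-{2-[2,4,6-tris(benzyloxy)phenyl]ethyl}-2H-pyran-2-one | COC1=CC(=O)OC(CCc2c(OCc3ccccc3)cc(OCc3ccccc3)cc2OCc2ccccc2)=C1C | intermediate
11 | methyl (2E)-3-methoxy-4-methyl-5-oxo-7-[2,4,6-tris(benzyloxy)phenyl]hept-2-enoate (ester cis to the ketone chain; racemic at C4; not isolated) | COC(=O)/C=C(\C(C)C(=O)CCc1c(OCc2ccccc2)cc(OCc2ccccc2)cc1OCc1ccccc1)OC | intermediate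
12 | 5-methoxy-4-methyl-2-{[2,4,6-tris(benzyloxy)phenyl]methyl}benzene-1,3-diol | COc1cc(O)c(Cc2c(OCc3ccccc3)cc(OCc3ccccc3)cc2OCc2ccccc2)c(O)c1C | intermediate
13 | 2-[(2,6-dihydroxy-4-methoxy-3-methylphenyl)methyl]benzene-1,3,5-triol | COc1cc(O)c(Cc2c(O)cc(O)cc2O)c(O)c1C | intermediate
14 | butyryl chloride | CCCC(=O)Cl | starting material
15 | 1-{3-[(3-butanoyl-2,6-dihydroxy-4-methoxy-5-methylphenyl)methyl]-2,4,6-trihydroxyphenyl}butan-1-one | CCCC(=O)c1c(O)cc(O)c(Cc2c(O)c(C)c(OC)c(C(=O)CCC)c2O)c1O | intermediate
16 | phloroglucinol | Oc1cc(O)cc(O)c1 | starting material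
17 | 1-(2,4,6-trihydroxyphenyl)butan-1-one | CCCC(=O)c1c(O)cc(O)cc1O | intermediate
18 | 1-(2,4,6-trihydroxy-3-methylphenyl)butan-1-one (not isolated) | CCCC(=O)c1c(O)cc(O)c(C)c1O | intermediate
19 | 2-butanoyl-3,5-dihydroxy-6,6-dimethylcyclohexa-2,4-dien-1-one | CCCC(=O)C1=C(O)C=C(O)C(C)(C)C1=O | intermediate
20 | 2-butanoyl-4-[(dimethylamino)methyl]-3,5-dihydroxy-6,6-dimethylcyclohexa-2,4-dien-1-one | CCCC(=O)C1=C(O)C(CN(C)C)=C(O)C(C)(C)C1=O | intermediate
21 | 2-butanoyl-3-hydroxy-6,6-dimethyl-4-methylidenecyclohex-2-ene-1,5-dione (not isolated) | CCCC(=O)C1=C(O)C(=C)C(=O)C(C)(C)C1=O | intermediate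
22 | Filixsaure | CCCC(=O)C1=C(O)C(Cc2c(O)c(Cc3c(O)c(C)c(OC)c(C(=O)CCC)c3O)c(O)c(C(=O)CCC)c2O)=C(O)C(C)(C)C1=O | target

**Step count**

Total: 13 steps. Longest linear sequence: 9 steps (steps 1, 2, 3, 5, 6, 7, 8, 9, 13).

**Steps most likely to fail**

Step 7. The opened chain may rest as the anion deprotonated at C3, in which the ester is deactivated by conjugation, so that closure from C1 is slow and the material returns to the pyranone or is cut at the ketone by methoxide (retro-Claisen). The fallback puts an acyl activating group on C1. It sets out from 5 and 7: 5 is lithiated at the 6-methyl group with LiN(i-Pr)2 in THF at −78 °C and added to 7, and the carbinol 8 is isolated this time. Dess–Martin periodinane oxidises it to 4-methoxy-5-methyl-6-{2-oxo-2-[2,4,6-tris(benzyloxy)phenyl]ethyl}-2H-pyran-2-one F1. In F1, C1 is the CH2 of a 1,3-dicarbonyl unit, and Mg(OMe)2 in refluxing MeOH should open the lactone and close the same C1–C6 bond under mild conditions, the classical conversion of 6-(2-oxoalkyl)-4-methoxy-2-pyranones into acylphloroglucinol monomethyl ethers. This gives (2,6-dihydroxy-4-methoxy-3-methylphenyl)[2,4,6-tris(benzyloxy)phenyl]methanone F2. The ortho-hydroxy diaryl ketone is then taken to the methylene with ClCO2Et/Et3N followed by NaBH4 in aqueous THF (reduction through the ortho-quinone methide), which comes back to the route at 12.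

Step 9. Before the rings carry their ketones, the CH2 bridge joins two phloroglucinol-type rings and may be cleaved by ipso-protonation under AlCl3/HCl, and AlCl3 may also take off the C4 methyl ether next to the new ketone. The fallback brings in both butyryl groups without a strong Lewis acid. It sets out from 12: BnBr/K2CO3 in DMF gives 1,3-bis(benzyloxy)-5-methoxy-4-methyl-2-{[2,4,6-tris(benzyloxy)phenyl]methyl}benzene F3. Double Vilsmeier–Haack formylation (POCl3, DMF) at ring C C5 and at one ring B carbon gives 2,4-bis(benzyloxy)-6-methoxy-5-methyl-3-{[2,4,6-tris(benzyloxy)-3-formylphenyl]methyl}benzaldehyde F4. n-PrMgBr gives the bis(1-hydroxybutyl) pentabenzyl ether F5, a mixture of diastereomers, and Dess–Martin periodinane gives the bis(butanoyl) pentabenzyl ether F6. Hydrogenolysis (H2, Pd/C) then comes back to the route at 15.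

Step 13. The methide 21 may be consumed by self-reaction, or the aminomethyl group may be lost so that free 19 captures 21 to give the symmetric ring A–CH2–ring A dimer, faster than the hindered, hydrogen-bonded ring B carbon of 15 adds. The fallback reverses the roles of the partners. It sets out from 15: [CH2=NMe2]I with i-Pr2NEt in CH2Cl2 aminomethylates the one free ring B carbon to give 1-{3-[(3-butanoyl-2,6-dihydroxy-4-methoxy-5-methylphenyl)methyl]-5-[(dimethylamino)methyl]-2,4,6-trihydroxyphenyl}butan-1-one F7. Heating F7 with an excess of 19 in dioxane releases the ring B ortho-quinone methide, which the strongly nucleophilic enol carbon C4 of 19 should capture, coming back to the route at 22.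

**Further compounds**

F1 | step 7 | 4-methoxy-5-methyl-6-{2-oxo-2-[2,4,6-tris(benzyloxy)phenyl]ethyl}-2H-pyran-2-one | COC1=CC(=O)OC(CC(=O)c2c(OCc3ccccc3)cc(OCc3ccccc3)cc2OCc2ccccc2)=C1C
F2 | step 7 | (2,6-dihydroxy-4-methoxy-3-methylphenyl)[2,4,6-tris(benzyloxy)phenyl]methanone | COc1cc(O)c(C(=O)c2c(OCc3ccccc3)cc(OCc3ccccc3)cc2OCc2ccccc2)c(O)c1C
F3 | step 9 | 1,3-bis(benzyloxy)-5-methoxy-4-methyl-2-{[2,4,6-tris(benzyloxy)phenyl]methyl}benzene | COc1cc(OCc2ccccc2)c(Cc2c(OCc3ccccc3)cc(OCc3ccccc3)cc2OCc2ccccc2)c(OCc2ccccc2)c1C
F4 | step 9 | 2,4-bis(benzyloxy)-6-methoxy-5-methyl-3-{[2,4,6-tris(benzyloxy)-3-formylphenyl]methyl}benzaldehyde | COc1c(C=O)c(OCc2ccccc2)c(Cc2c(OCc3ccccc3)cc(OCc3ccccc3)c(C=O)c2OCc2ccccc2)c(OCc2ccccc2)c1C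
F5 | step 9 | 1-{2,4-bis(benzyloxy)-6-methoxy-5-methyl-3-[(2,4,6-tris(benzyloxy)-3-(1-hydroxybutyl)phenyl)methyl]phenyl}butan-1-ol (mixture of diastereomers) | COc1c(C(O)CCC)c(OCc2ccccc2)c(Cc2c(OCc3ccccc3)cc(OCc3ccccc3)c(C(O)CCC)c2OCc2ccccc2)c(OCc2ccccc2)c1C
F6 | step 9 | 1-{2,4-bis(benzyloxy)-6-methoxy-5-methyl-3-[(2,4,6-tris(benzyloxy)-3-butanoylphenyl)methyl]phenyl}butan-1-one | COc1c(C(=O)CCC)c(OCc2ccccc2)c(Cc2c(OCc3ccccc3)cc(OCc3ccccc3)c(C(=O)CCC)c2OCc2ccccc2)c(OCc2ccccc2)c1C
F7 | step 13 | 1-{3-[(3-butanoyl-2,6-dihydroxy-4-methoxy-5-methylphenyl)methyl]-5-[(dimethylamino)methyl]-2,4,6-trihydroxyphenyl}butan-1-one | CCCC(=O)c1c(O)c(CN(C)C)c(O)c(Cc2c(O)c(C)c(OC)c(C(=O)CCC)c2O)c1O
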